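**Plan**
- Cuts: first the two MOM acetals on O3 and O5. Next the C3'–O and C5'–O bonds of ring B, back to two C–H bonds of a 4-methoxyphenyl group. Then O5–H back to O5–CH3, the C3–O bond, O1–C2 of ring C, and the C2–C3 bond (the chalcone alkene).
- Enabling feature: in ring B the oxygens at C3' and C5' flank the C4' methoxy group, so in the 4'-methoxyflavonol these two C–H bonds have only a small OMe as neighbour. C2'–H and C6'–H abut the fully substituted C2 of ring C. C6–H, the only C–H of ring A, lies between O5 and O7.
- Forward: rings A and B are bought and joined by Claisen–Schmidt condensation, and oxidative oxa-Michael closure makes ring C. C3 hydroxylation, 5-O-demethylation, double MOM protection, twofold C–H borylation/oxidation and MOM removal follow.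
- Stereochemistry: the target has no stereocentre. The E-alkene of the chalcone and the racemic epoxide are transient and are erased on the way.

Key step: step 6

Assumption: 1 is taken as a catalogue compound, and the dimethyldioxirane solution is made beforehand from acetone and KHSO5 by the standard procedure.

Step 1
Reactants: 1 2'-hydroxy-3',4',6'-trimethoxyacetophenone; 2 4-methoxybenzaldehyde
Product: 3 (E)-1-(2-hydroxy-3,4,6-trimethoxyphenyl)-3-(4-methoxyphenyl)prop-2-en-1-one
Conditions: KOH (50 % aq), EtOH, rt; then dilute HCl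
Reagents that add atoms: none
Why: Claisen–Schmidt condensation, in which the methyl ketone enolate of 1 adds to the non-enolisable aldehyde 2 and E1cB loss of water gives the conjugated enone in its thermodynamically favoured E geometry.

Step 2
Reactants: 3 (E)-1-(2-hydroxy-3,4,6-trimethoxyphenyl)-3-(4-methoxyphenyl)prop-2-en-1-one
Product: 4 5,7,8-trimethoxy-2-(4-methoxyphenyl)-4H-chromen-4-one
Conditions: I2 (10 mol %), DMSO, 130 °C
Reagents that add atoms: none
Why: Iodine-catalysed oxidative cyclisation of a 2'-hydroxychalcone, a standard entry to polymethoxyflavones, in which 6-endo oxa-Michael closure of the phenol onto the β-carbon forms O1–C2 and ring C, and α-iodination with loss of HI (iodine being regenerated by DMSO) dehydrogenates the flavanone.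

Step 3
Reactants: 4 5,7,8-trimethoxy-2-(4-methoxyphenyl)-4H-chromen-4-one
Product: 6 3-hydroxy-5,7,8-trimethoxy-2-(4-methoxyphenyl)-4H-chromen-4-one, via flavone 2,3-epoxide 5 (not isolated)
Conditions: dimethyldioxirane (acetone solution, excess), CH2Cl2, 0 °C to rt; then p-TsOH (cat), CH2Cl2, rt
Reagents that add atoms: dimethyldioxirane, CC1(C)OO1
Why: Dimethyldioxirane epoxidation of the C2=C3 bond and acid-catalysed opening of the epoxide with loss of H3 is an established flavone-to-flavonol oxidation of polymethoxyflavones, chosen because the Algar–Flynn–Oyamada oxidation of a 6'-methoxychalcone such as 3 tends to be diverted to aurones.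

Step 4
Reactants: 6 3-hydroxy-5,7,8-trimethoxy-2-(4-methoxyphenyl)-4H-chromen-4-one
Product: 7 3,5-dihydroxy-7,8-dimethoxy-2-(4-methoxyphenyl)-4H-chromen-4-one
Conditions: AlCl3 (excess), MeCN, 70 °C; then 2 M HCl, 70 °C
Reagents that add atoms: none
Why: Chelation-controlled Lewis-acid ether cleavage, well known for 5-methoxyflavones and 5-methoxyflavonols, in which aluminium held at the C4 carbonyl activates only the peri 5-methoxy group for attack of chloride on its methyl carbon, while the 7-, 8- and 4'-methoxy groups lack such an anchor.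

Step 5
Reactants: 7 3,5-dihydroxy-7,8-dimethoxy-2-(4-methoxyphenyl)-4H-chromen-4-one
Product: 8 7,8-dimethoxy-3,5-bis(methoxymethoxy)-2-(4-methoxyphenyl)-4H-chromen-4-one
Conditions: NaH (3 equiv), MOMCl (3 equiv), DMF, 0 °C to rt
Reagents that add atoms: chloromethyl methyl ether (MOMCl), COCCl
Why: Williamson-type O-alkylation with a highly reactive α-chloro ether, in which full deprotonation by NaH breaks the hydrogen bond between 5-OH and the C4 carbonyl that makes this hydroxyl sluggish under amine bases.

Step 6
Reactants: 8 7,8-dimethoxy-3,5-bis(methoxymethoxy)-2-(4-methoxyphenyl)-4H-chromen-4-one; 9 bis(pinacolato)diboron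
Product: 11 2-(3,5-dihydroxy-4-methoxyphenyl)-7,8-dimethoxy-3,5-bis(methoxymethoxy)-4H-chromen-4-one, via 3',5'-bis(pinacolboronate) 10 (not isolated)
Conditions: [Ir(OMe)(cod)]2 (2 × 2.5 mol %), 4,4'-di-tert-butyl-2,2'-bipyridine (dtbpy, 2 × 5 mol %), 9 (3 equiv), THF, 80 °C, sealed tube; then NaBO3·4H2O, THF/H2O, rt
Reagents that add atoms: NaBO3·4H2O (source of both new oxygen atoms; dimeric anion, crystal water omitted), [Na+].[Na+].O[B-]1(O)OO[B-](O)(O)OO1
Why: Proposed new method: [Ir(OMe)(cod)]2, dtbpy and 9 form the 16-electron trisboryl complex (dtbpy)Ir(Bpin)3 of trivalent iridium, which cleaves an aryl C–H bond to a pentavalent iridium aryl hydride, releases the aryl boronate by C–B reductive elimination and is restored by 9; two such cycles give 10, and perborate then adds to each boron and triggers a 1,2-shift of the aryl carbon from B to O, so that C3'–O and C5'–O are both made in one pot. The closest known reaction type is the one-pot iridium-catalysed C–H borylation/oxidation of arenes to phenols, which is established for a single borylation beside the methoxy group of 4-substituted anisoles; the second borylation on the other flank of the same methoxy group, and a flavonol as substrate, go beyond that. No ring is closed and no stereocentre is created. The step needs site selectivity for C3'–H and C5'–H, and sterics in 8 supply it: C2'–H and C6'–H sit beside the fully substituted C2 of ring C, whose 3-OMOM group twists ring B out of the chromone plane and hangs over them, C6–H of ring A is wedged between the oxygen substituents at C5 and C7, and the MOM and methyl groups offer only unreactive sp3 C–H bonds, while the C4' methoxy group is the smallest neighbour available and also acidifies its ortho C–H bonds. After the first borylation C2' is closed off between C1' and boron, so the choice is again between a site beside OMe (C5', meta to boron as in the usual pattern of multiple borylation) and a site beside the chromone (C6'); the methoxy group must turn perpendicular to ring B to admit the catalyst, and excess 9, 80 °C and a second catalyst charge are meant to pay for that. The MOM ethers tolerate the neutral borylation and the mildly basic perborate and keep the 3-hydroxy-4-pyranone, which alkaline peroxide would degrade, masked during the oxidation.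

Step 7
Reactants: 11 2-(3,5-dihydroxy-4-methoxyphenyl)-7,8-dimethoxy-3,5-bis(methoxymethoxy)-4H-chromen-4-one
Product: 12 2-(3,5-dihydroxy-4-methoxyphenyl)-3,5-dihydroxy-7,8-dimethoxy-4H-chromen-4-one (target)
Conditions: HCl (1.25 M in MeOH), 45 °C
Reagents that add atoms: none
Why: Acid-catalysed acetal exchange (MOM cleavage) in which methanol traps the methoxymethyl cation as dimethoxymethane, the aryl methyl ethers are inert, and the conditions are far milder than those that bring about a Wessely–Moser rearrangement of the 5,7,8-oxygenated ring A.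

**Compound list**
1 | 2'-hydroxy-3',4',6'-trimethoxyacetophenone | CC(=O)c1c(O)c(OC)c(OC)cc1OC | starting material
2 | 4-methoxybenzaldehyde | COc1ccc(C=O)cc1 | starting material
3 | (E)-1-(2-hydroxy-3,4,6-trimethoxyphenyl)-3-(4-methoxyphenyl)prop-2-en-1-one | COc1ccc(/C=C/C(=O)c2c(O)c(OC)c(OC)cc2OC)cc1 | intermediate
4 | 5,7,8-trimethoxy-2-(4-methoxyphenyl)-4H-chromen-4-one | COc1ccc(cc1)-c1cc(=O)c2c(OC)cc(OC)c(OC)c2o1 | intermediate
5 | 2,3-epoxy-5,7,8-trimethoxy-2-(4-methoxyphenyl)chroman-4-one (racemic; the cis ring fusion is the only possible one; not isolated) | COc1ccc(cc1)C12Oc3c(OC)c(OC)cc(OC)c3C(=O)C1O2 | intermediate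
6 | 3-hydroxy-5,7,8-trimethoxy-2-(4-methoxyphenyl)-4H-chromen-4-one | COc1ccc(cc1)-c1oc2c(OC)c(OC)cc(OC)c2c(=O)c1O | intermediate
7 | 3,5-dihydroxy-7,8-dimethoxy-2-(4-methoxyphenyl)-4H-chromen-4-one | COc1ccc(cc1)-c1oc2c(OC)c(OC)cc(O)c2c(=O)c1O | intermediate
8 | 7,8-dimethoxy-3,5-bis(methoxymethoxy)-2-(4-methoxyphenyl)-4H-chromen-4-one | COCOc1cc(OC)c(OC)c2oc(-c3ccc(OC)cc3)c(OCOC)c(=O)c12 | intermediate
9 | bis(pinacolato)diboron | CC1(C)OB(OC1(C)C)B1OC(C)(C)C(C)(C)O1 | starting material
10 | 7,8-dimethoxy-3,5-bis(methoxymethoxy)-2-[4-methoxy-3,5-bis(4,4,5,5-tetramethyl-1,3,2-dioxaborolan-2-yl)phenyl]-4H-chromen-4-one (not isolated) | COCOc1cc(OC)c(OC)c2oc(-c3cc(B4OC(C)(C)C(C)(C)O4)c(OC)c(B4OC(C)(C)C(C)(C)O4)c3)c(OCOC)c(=O)c12 | intermediate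
11 | 2-(3,5-dihydroxy-4-methoxyphenyl)-7,8-dimethoxy-3,5-bis(methoxymethoxy)-4H-chromen-4-one | COCOc1cc(OC)c(OC)c2oc(-c3cc(O)c(OC)c(O)c3)c(OCOC)c(=O)c12 | intermediate
12 | 2-(3,5-dihydroxy-4-methoxyphenyl)-3,5-dihydroxy-7,8-dimethoxy-4H-chromen-4-one | COc1cc(O)c2c(=O)c(O)c(-c3cc(O)c(OC)c(O)c3)oc2c1OC | target

Total step count: 7. Longest linear sequence: 7 steps (1 to 12).

**Steps most likely to fail**

Step 6. The reaction may stall after the first C–H borylation because the methoxy group is geared toward the free flank. The second borylation may drift to C6', or the Lewis-basic pyranone may deactivate the catalyst. The fallback brings both ring B sites in as C–Br bonds; it sets out from 1 and returns at 10. Acetophenone 1 is condensed (KOH, EtOH) with commercial 3,5-dibromo-4-methoxybenzaldehyde F1 to the dibromochalcone F2. This is carried through the operations of steps 2 to 5: I2/DMSO to the dibromoflavone F3, dimethyldioxirane to its epoxide F4, p-TsOH to the dibromoflavonol F5, AlCl3/MeCN to the 3,5-diol F6, and NaH/MOMCl to the bis-MOM dibromide F7. Twofold Miyaura borylation (Pd(dppf)Cl2, KOAc, 9, dioxane, 90 °C) should then give 10, which is oxidised with NaBO3·4H2O as in step 6.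

Step 4. Aluminium may be sequestered in the five-membered chelate of O3 and the C4 carbonyl, so that cleavage at O5 is slow and forcing leads to loss of further methyl groups (O8, O4'). The fallback moves the dealkylation ahead of the C3 oxidation, onto a substrate with a single chelating site; it sets out from 4 and returns at 8. Flavone 4 is treated with AlCl3/MeCN to give the 5-hydroxyflavone F8. NaH/MOMCl in DMF gives the 5-O-MOM flavone F9, and dimethyldioxirane gives the epoxide F10. This should isomerise on silica gel, without added acid, to the 3-hydroxy-5-O-MOM flavone F11. MOMCl and i-Pr2NEt in CH2Cl2 then cap O3 to give 8.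

Step 3. Oxygen transfer to the electron-poor C2=C3 bond may be slow, with decay of the reagent and competing oxidation of the electron-rich ring A. The fallback replaces electrophilic oxygen transfer by deprotonation and boronate oxidation; it sets out from 4 and returns at 6. LiN(i-Pr)2 (THF, −78 °C) removes H3 to give the carbonyl-stabilised 3-lithioflavone F12. B(OMe)3 traps it as the dimethyl boronate F13, and H2O2/AcOH oxidises the C3–B bond to give 6.

**Further compounds**
F1 | step 6 | 3,5-dibromo-4-methoxybenzaldehyde (commercial) | COc1c(Br)cc(C=O)cc1Br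
F2 | step 6 | (E)-3-(3,5-dibromo-4-methoxyphenyl)-1-(2-hydroxy-3,4,6-trimethoxyphenyl)prop-2-en-1-one | COc1c(Br)cc(/C=C/C(=O)c2c(O)c(OC)c(OC)cc2OC)cc1Br
F3 | step 6 | 2-(3,5-dibromo-4-methoxyphenyl)-5,7,8-trimethoxy-4H-chromen-4-one | COc1c(Br)cc(cc1Br)-c1cc(=O)c2c(OC)cc(OC)c(OC)c2o1
F4 | step 6 | 2-(3,5-dibromo-4-methoxyphenyl)-2,3-epoxy-5,7,8-trimethoxychroman-4-one (racemic) | COc1c(Br)cc(cc1Br)C12Oc3c(OC)c(OC)cc(OC)c3C(=O)C1O2
F5 | step 6 | 2-(3,5-dibromo-4-methoxyphenyl)-3-hydroxy-5,7,8-trimethoxy-4H-chromen-4-one | COc1c(Br)cc(cc1Br)-c1oc2c(OC)c(OC)cc(OC)c2c(=O)c1O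
F6 | step 6 | 2-(3,5-dibromo-4-methoxyphenyl)-3,5-dihydroxy-7,8-dimethoxy-4H-chromen-4-one | COc1c(Br)cc(cc1Br)-c1oc2c(OC)c(OC)cc(O)c2c(=O)c1O
F7 | step 6 | 2-(3,5-dibromo-4-methoxyphenyl)-7,8-dimethoxy-3,5-bis(methoxymethoxy)-4H-chromen-4-one | COCOc1cc(OC)c(OC)c2oc(-c3cc(Br)c(OC)c(Br)c3)c(OCOC)c(=O)c12
F8 | step 4 | 5-hydroxy-7,8-dimethoxy-2-(4-methoxyphenyl)-4H-chromen-4-one | COc1ccc(cc1)-c1cc(=O)c2c(O)cc(OC)c(OC)c2o1
F9 | step 4 | 7,8-dimethoxy-5-(methoxymethoxy)-2-(4-methoxyphenyl)-4H-chromen-4-one | COCOc1cc(OC)c(OC)c2oc(-c3ccc(OC)cc3)cc(=O)c12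
F10 | step 4 | 2,3-epoxy-7,8-dimethoxy-5-(methoxymethoxy)-2-(4-methoxyphenyl)chroman-4-one (racemic) | COCOc1cc(OC)c(OC)c2OC3(c4ccc(OC)cc4)OC3C(=O)c12
F11 | step 4 | 3-hydroxy-7,8-dimethoxy-5-(methoxymethoxy)-2-(4-methoxyphenyl)-4H-chromen-4-one | COCOc1cc(OC)c(OC)c2oc(-c3ccc(OC)cc3)c(O)c(=O)c12
F12 | step 3 | 3-lithio-5,7,8-trimethoxy-2-(4-methoxyphenyl)-4H-chromen-4-one | [Li]c1c(-c2ccc(OC)cc2)oc2c(OC)c(OC)cc(OC)c2c1=O
F13 | step 3 | dimethyl [5,7,8-trimethoxy-2-(4-methoxyphenyl)-4-oxo-4H-chromen-3-yl]boronate | COB(OC)c1c(-c2ccc(OC)cc2)oc2c(OC)c(OC)cc(OC)c2c1=O
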